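**Retrosynthetic overview**
- The only strategic bond is the diaryl ether C–O bond between ring A (OMe, two Br) and ring B (2,4-dibromophenyl). All four bromines and the methyl ether are bought in place, so no late bromination has to be regiocontrolled.
- Ring A is the nucleophile: 3,5-dibromo-2-methoxyphenol, made from the commercial 3,5-dibromo-2-methoxybenzaldehyde by a Dakin-type Baeyer–Villiger oxidation.
- Ring B is the electrophile: a (2,4-dibromophenyl)(2,4,6-trimethoxyphenyl)iodonium salt, made in one pot from commercial 2,4-dibromo-1-iodobenzene.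
- The union is a metal-free O-arylation at 40 °C, chosen because no C–Br bond can react under these conditions. A direct copper-catalysed coupling would save one step but has to discriminate one C–I from four C–Br bonds, so it is kept as a fallback.
- No ring is formed: both benzene rings are purchased intact, ring A being elaborated first, then ring B, then the two are joined.

Assumption: the target has no stereocentre and no stable stereogenic axis, so it is achiral and "single enantiomer" is taken to mean the compound exactly as drawn.

**Step 1**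
Reactants: 1 3,5-dibromo-2-methoxybenzaldehyde
Product: 3 3,5-dibromo-2-methoxyphenol, via aryl formate 2 (not isolated)
Conditions: mCPBA (1.3 equiv), CH2Cl2, 0 °C to rt; aq. NaHCO3 wash; then K2CO3 (cat.), MeOH, rt
Reagents that add atoms: mCPBA (3-chloroperoxybenzoic acid), O=C(OO)c1cccc(Cl)c1
Why: Baeyer–Villiger (Dakin-type) oxidation, in which the ortho-methoxy aryl group migrates in preference to hydride to give the aryl formate, which mild methanolysis cleaves to the phenol, while the C–Br bonds and the methyl ether are inert to peracid and no stereocentre is involved.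

**Step 2**
Reactants: 4 2,4-dibromo-1-iodobenzene; 5 1,3,5-trimethoxybenzene
Product: 7 (2,4-dibromophenyl)(2,4,6-trimethoxyphenyl)iodonium 4-methylbenzenesulfonate, via hydroxy(tosyloxy)iodoarene 6 (not isolated)
Conditions: mCPBA (1.0 equiv), TsOH·H2O (1.0 equiv), MeCN, 77 °C, 30 min; then 5 (1.0 equiv), 77 °C to rt; Et2O trituration
Reagents that add atoms: TsOH·H2O (4-methylbenzenesulfonic acid monohydrate), Cc1ccc(cc1)S(=O)(=O)O.O
Why: One-pot diaryliodonium salt synthesis, in which the aryl iodide is oxidised to a Koser-type trivalent-iodine species that undergoes electrophilic aromatic substitution on the very electron-rich trimethoxybenzene (added only after the peracid is consumed), the peracid oxygen leaving as water and no stereocentre being involved.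

**Step 3**
Reactants: 3 3,5-dibromo-2-methoxyphenol; 7 (2,4-dibromophenyl)(2,4,6-trimethoxyphenyl)iodonium 4-methylbenzenesulfonate
Product: 9 1,5-dibromo-3-(2,4-dibromophenoxy)-2-methoxybenzene, via potassium phenoxide 8 (not isolated)
Conditions: KOtBu (1.0 equiv), THF, 0 °C; then 7 (1.2 equiv), 40 °C
Reagents that add atoms: none
Why: Metal-free O-arylation of a phenoxide with a diaryliodonium salt (ligand coupling at trivalent iodine), in which the more electron-poor, ortho-substituted 2,4-dibromophenyl group is transferred and the trimethoxyphenyl group leaves as its iodide, none of the four C–Br bonds reacting at 40 °C without a transition metal and no stereocentre being involved.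

**Compound list**
1 | 3,5-dibromo-2-methoxybenzaldehyde | COc1c(Br)cc(Br)cc1C=O | starting material
2 | 3,5-dibromo-2-methoxyphenyl formate | COc1c(Br)cc(Br)cc1OC=O | intermediate
3 | 3,5-dibromo-2-methoxyphenol | COc1c(Br)cc(Br)cc1O | intermediate
4 | 2,4-dibromo-1-iodobenzene | Brc1ccc(I)c(Br)c1 | starting material
5 | 1,3,5-trimethoxybenzene | COc1cc(OC)cc(OC)c1 | starting material
6 | 2,4-dibromo-1-[hydroxy(tosyloxy)iodo]benzene | Cc1ccc(cc1)S(=O)(=O)OI(O)c1ccc(Br)cc1Br | intermediate
7 | (2,4-dibromophenyl)(2,4,6-trimethoxyphenyl)iodonium 4-methylbenzenesulfonate | COc1cc(OC)c([I+]c2ccc(Br)cc2Br)c(OC)c1.Cc1ccc(cc1)S(=O)(=O)[O-] | intermediate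
8 | potassium 3,5-dibromo-2-methoxyphenolate | COc1c(Br)cc(Br)cc1[O-].[K+] | intermediate
9 | 1,5-dibromo-3-(2,4-dibromophenoxy)-2-methoxybenzene | COc1c(Br)cc(Br)cc1Oc1ccc(Br)cc1Br | target

**Totals**
Total step count: 3. Longest linear sequence: 2 (1 → 3 → 9, or 4 → 7 → 9).

**Steps most likely to fail, with fallbacks**

Step 3 (most at risk). The phenoxide is hindered and weakly nucleophilic, and wrong-aryl transfer or aryne-type cine products could appear. The fallback sets out from 3 and comes back at 9, building ring B's second bromine after the ether bond. SNAr of 3 with 4-bromo-1-fluoro-2-nitrobenzene (O=[N+]([O-])c1cc(Br)ccc1F; K2CO3, DMF, 60 °C) gives 1,5-dibromo-3-(4-bromo-2-nitrophenoxy)-2-methoxybenzene F6. Reduction that spares C–Br (Fe powder, NH4Cl, EtOH/H2O, 80 °C) gives 5-bromo-2-(3,5-dibromo-2-methoxyphenoxy)aniline F7. Diazotisation (NaNO2, aq. HBr, MeCN, 0 °C) gives 5-bromo-2-(3,5-dibromo-2-methoxyphenoxy)benzenediazonium bromide F8, which a Sandmeyer reaction (CuBr, 60 °C) converts into 9.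

Step 1. Hydride rather than aryl migration would give the benzoic acid, because the ring carries two bromines and the flanked OMe is twisted out of conjugation. The fallback sets out from 1 and comes back at 3, replacing oxygen insertion by a nitrogen route. Pinnick oxidation of 1 (NaClO2, NaH2PO4, 2-methyl-2-butene, t-BuOH/H2O, rt) gives 3,5-dibromo-2-methoxybenzoic acid F1. Curtius rearrangement (DPPA, Et3N, toluene, rt then 90 °C) passes through 3,5-dibromo-2-methoxybenzoyl azide F2 and 1,5-dibromo-3-isocyanato-2-methoxybenzene F3. Hydrolysis in the same pot (aq. HCl, then base) gives 3,5-dibromo-2-methoxyaniline F4. Diazotisation (NaNO2, aq. H2SO4, 0 °C) gives 3,5-dibromo-2-methoxybenzenediazonium hydrogen sulfate F5, which is hydrolysed (Cu2O, Cu(NO3)2, H2O, rt) to 3.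

Step 2. Oxidation of the electron-poor, ortho-substituted aryl iodide may be sluggish, or the salt may not crystallise cleanly. The fallback sets out from 4 (with 3 as partner) and comes back at 9, using the aryl iodide itself instead of a trivalent-iodine reagent. It is an Ullmann-type etherification (CuI 10 mol %, picolinic acid 20 mol %, K3PO4, DMSO, 80 °C, slight excess of 4), relying on C–I reacting faster than any C–Br at or below 80 °C. It makes no new compound (entry F0).

**Further compounds**
F1 | step 1 | 3,5-dibromo-2-methoxybenzoic acid | COc1c(Br)cc(Br)cc1C(=O)O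
F2 | step 1 | 3,5-dibromo-2-methoxybenzoyl azide | COc1c(Br)cc(Br)cc1C(=O)N=[N+]=[N-]
F3 | step 1 | 1,5-dibromo-3-isocyanato-2-methoxybenzene | COc1c(Br)cc(Br)cc1N=C=O
F4 | step 1 | 3,5-dibromo-2-methoxyaniline | COc1c(Br)cc(Br)cc1N
F5 | step 1 | 3,5-dibromo-2-methoxybenzenediazonium hydrogen sulfate | COc1c(Br)cc(Br)cc1[N+]#N.OS(=O)(=O)[O-]
F0 | step 2 | none | none
F6 | step 3 | 1,5-dibromo-3-(4-bromo-2-nitrophenoxy)-2-methoxybenzene | COc1c(Br)cc(Br)cc1Oc1ccc(Br)cc1[N+](=O)[O-]
F7 | step 3 | 5-bromo-2-(3,5-dibromo-2-methoxyphenoxy)aniline | COc1c(Br)cc(Br)cc1Oc1ccc(Br)cc1N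
F8 | step 3 | 5-bromo-2-(3,5-dibromo-2-methoxyphenoxy)benzenediazonium bromide | COc1c(Br)cc(Br)cc1Oc1ccc(Br)cc1[N+]#N.[Br-]
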